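**Retrosynthetic overview**
- Numbering: ring A is C1(Me)=C2H–C3H(OH)–C4HBr–C5Me2–C6. Ring B is C6–C7H2–C8H2–C9(Me)Br–C10HCl–C11H2. C6 is the spiro atom.
- Feature: cutting C9–C10 turns ring B into two identical 3-oxobutyl arms on C6 (C7–C8–C9(=O)Me and C11–C10H2–C(=O)Me). C6 is then a prochiral centre of an achiral triketone, and one aldol bond delivers the C9 methyl carbinol and a C10 acetyl group, which serves as the masked chlorine.
- Disconnections, backwards: C3–OH (1,2-reduction), C4–Br (α′-bromination), C9–Br (from C9–OH), C10–Cl (from C10–O through a cyclic sulfate, inversion), C1–Me (vinylogous-ester transposition), C10–O (Baeyer–Villiger), C9–C10 (desymmetrising aldol), the two C6–arm bonds.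
- Ring order: ring A is bought with dimedone and ring B is closed in step 7. The second arm is attached by Mukaiyama–Michael addition because a second SN2 alkylation beside C5Me2 is not credible. C1 is methylated before chlorine is introduced so that no alkoxide ever sits next to a C–Cl bond.

Key step: step 7

Assumption: which pseudo-enantiomeric cinchona amine selects the pro-S arm cannot be derived safely from a model; the route is written for the quinine-derived amine, and the quinidine-derived one is taken if the mirror image of 12 is formed.

Step 1
Reactants: 1 dimedone; 2 isobutanol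
Product: 3 3-isobutoxy-5,5-dimethylcyclohex-2-en-1-one
Conditions: p-TsOH (cat.), toluene, reflux, Dean–Stark
Reagents that add atoms: none
Why: Acid-catalysed O-alkyl enol ether formation of a symmetrical cyclic 1,3-dione, driven by azeotropic removal of water, can give only one vinylogous ester.

Step 2
Reactants: 4 2-(2-bromoethyl)-2-methyl-1,3-dioxolane
Product: 5 2-(2-iodoethyl)-2-methyl-1,3-dioxolane
Conditions: NaI, acetone, reflux
Reagents that add atoms: sodium iodide [Na+].[I-]
Why: Finkelstein exchange at a primary carbon, driven by precipitation of the bromide salt, gives the more reactive alkylating agent and leaves the ketal untouched.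

Step 3
Reactants: 3 vinylogous ester; 5 iodo ketal
Product: 6 C6-monoalkylated vinylogous ester (racemic)
Conditions: LDA, THF, −78 °C; then 5 (excess), DMPU, −78 °C → rt
Reagents that add atoms: none
Why: Kinetic α′-deprotonation of a 3-alkoxyenone (Stork–Danheiser alkylation) gives the cross-conjugated enolate, whose only nucleophilic α′ carbon is C6, and SN2 attack on the primary iodide creates a merely tertiary, racemic centre that becomes planar again in step 4.

Step 4
Reactants: 6 monoalkylated vinylogous ester
Product: 7 tetrasubstituted silyl dienol ether (C1–OTMS, C1=C6, C2=C3–OiBu)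
Conditions: LDA, THF, −78 °C; TMSCl, −78 → 0 °C; pentane, filtration, used crude
Reagents that add atoms: chlorotrimethylsilane C[Si](C)(C)Cl
Why: A second kinetic α′-deprotonation removes the only remaining C6 proton faster than the γ protons at C4, and O-silylation fixes the enolate as an isolable 1-alkoxy-3-silyloxy-1,3-diene.

Step 5
Reactants: 7 silyl dienol ether; 8 methyl vinyl ketone
Product: 10 keto ketal (racemic; C6 quaternary), via arm silyl enol ether 9 (not isolated)
Conditions: 8 (2 equiv), Sc(OTf)3 (5 mol %), CH2Cl2, −78 → −20 °C; then 0.5 M aq. citric acid–THF, 0 °C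
Reagents that add atoms: none
Why: In this Mukaiyama–Michael addition the doubly donor-activated diene terminus C6 attacks the unsubstituted CH2 end of the Lewis-acid-bound enone, the least demanding carbon electrophile available, so the quaternary centre beside C5Me2 forms without an SN2 step, and silyl transfer restores the vinylogous ester.

Step 6
Reactants: 10 keto ketal
Product: 11 3-isobutoxy-5,5-dimethyl-6,6-bis(3-oxobutyl)cyclohex-2-en-1-one (achiral)
Conditions: PPTS (20 mol %), acetone–H2O 9:1, 50 °C
Reagents that add atoms: water O
Why: Mild acid hydrolysis cleaves the dialkyl ketal, which ionises far more readily than the resonance-stabilised vinylogous ester is hydrolysed, and the acidity is too low to start an aldol reaction.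

Step 7
Reactants: 11 achiral bis(3-oxobutyl) vinylogous ester
Product: 12 spiro ketol (6S,9S,10R): C9 tertiary OH on the C5 side of ring B, C10 acetyl cis to that OH
Conditions: 9-amino-9-deoxy-epi-quinine (20 mol %), PhCO2H (40 mol %), H2O (5 equiv), toluene, 0 °C → rt, stopped at full conversion, short silica filtration
Reagents that add atoms: none
Why: The primary amine condenses reversibly with either methyl ketone, but only the internal (Z)-enamine of one arm can reach the carbonyl group of the other arm, so its C10 adds to C9 and hydrolysis of the product iminium ion releases ketol and catalyst. The closest known reactions are the amine-catalysed enantiogroup-differentiating aldol cyclisation of prochiral triketones (Hajos–Parrish type) and the amine-catalysed 6-enolexo aldolisation of 1,7-dicarbonyl compounds. Ring B closes in the 6-(enolexo)-exo-trig mode through a chair. C9 and C10 are set by that chair (C9 methyl and the C10 enamine carbon equatorial, the C9 oxygen axial and hydrogen-bonded to the protonated quinuclidine, a geometry that needs the Z-enamine open to a primary but not to a secondary amine), and their relation to C6 follows from the strong preference of quaternary C5 for the equatorial site and of the flat C1 carbonyl for the axial site on C6. With the chair fixed, the pro-S arm as nucleophile gives 12 and the pro-R arm its mirror image, so the enamine-face preference of the catalyst decides the absolute configuration of all three centres at once. The step needs chemoselectivity for the arm ketone, secured because C1 is a hindered and deactivated vinylogous ester carbonyl and the terminal enamine would have to close an eight-membered ring, and it needs survival of the ketol, helped by added water, low temperature and the slow re-condensation of the α-branched, internally hydrogen-bonded acetyl group.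

Step 8
Reactants: 12 spiro ketol
Product: 13 hydroxy acetate (6S,9S,10R): C10–OAc in place of C10–acetyl
Conditions: mCPBA (2.5 equiv), CH2Cl2, 0 °C → rt
Reagents that add atoms: 3-chloroperbenzoic acid OOC(=O)c1cccc(Cl)c1
Why: In the Baeyer–Villiger oxidation secondary C10 migrates in preference to methyl with retention, the C9–OH hydrogen bond activates the acetyl carbonyl, the push–pull C2=C3 bond and the C1 carbonyl are poor partners for the peracid, and removal of the β-hydroxy ketone closes the retro-aldol and dehydration channels.

Step 9
Reactants: 13 hydroxy acetate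
Product: 15 diol enone (6S,9S,10R): C1–Me, C3=O, cis C9–OH/C10–OH, via C1 carbinol triol 14 (not isolated)
Conditions: CeCl3 (7 equiv), MeLi (7 equiv), THF, −78 → 0 °C; then 2 M aq. HCl, THF, rt
Reagents that add atoms: methyllithium [Li]C; water O
Why: Organocerium 1,2-addition to the hindered C1 carbonyl (cerium suppresses γ-deprotonation at C4), followed by acid hydrolysis of the enol ether with loss of the C1 hydroxyl (Stork–Danheiser transposition), gives the C1-methyl C3-enone, the same reagent cleaves the acetate, and no epoxide can form because no chlorine is present yet.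

Step 10
Reactants: 15 diol enone
Product: 16 cyclic sulfite (mixture at sulfur)
Conditions: SOCl2, Et3N, CH2Cl2, 0 °C
Reagents that add atoms: thionyl chloride O=S(Cl)Cl
Why: The cis-1,2-diol closes a five-membered cyclic sulfite through the fast-reacting secondary hydroxyl, no C–O bond is broken, and the configuration at sulfur is erased in the next step.

Step 11
Reactants: 16 cyclic sulfite
Product: 17 cyclic sulfate
Conditions: RuCl3·xH2O (1 mol %), NaIO4 (1.5 equiv), MeCN–CH2Cl2–H2O, 0 °C, 15 min
Reagents that add atoms: sodium periodate [Na+].[O-]I(=O)(=O)=O
Why: Ruthenium tetroxide-catalysed oxidation of sulfite to sulfate is complete within minutes at 0 °C, much faster than attack on the electron-poor, trisubstituted and flanked enone double bond.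

Step 12
Reactants: 17 cyclic sulfate
Product: 19 chlorohydrin enone (6S,9S,10S): C10–Cl on the C1 side of ring B and trans to C9–OH, via lithium sulfate monoester 18 (not isolated)
Conditions: LiCl (5 equiv), DMF, 50 °C; then H2SO4 (cat.), H2O (2 equiv), THF, rt
Reagents that add atoms: lithium chloride [Li+].[Cl-]
Why: In the SN2 opening of the cyclic sulfate, chloride attacks secondary C10 rather than fully substituted C9 and inverts it, the sulfate-bound C9 oxygen cannot trigger a semipinacol shift, and the monoester is then hydrolysed at sulfur so that C9 keeps its configuration.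

Step 13
Reactants: 19 chlorohydrin enone
Product: 20 bromochloro enone (6S,9S,10S): C9–Br trans to C10–Cl
Conditions: TMSBr (3 equiv), CH2Cl2, −40 → 0 °C; aq. NaHCO3
Reagents that add atoms: bromotrimethylsilane C[Si](C)(C)Br
Why: SN1-type bromination of the tertiary alcohol ionises the silylated C9 oxygen within a contact ion pair in a non-polar solvent, and because the vicinal chlorine shields its own face by chloronium-type bridging and dipole repulsion, bromide should enter on the face the oxygen left, anti to chlorine, with net retention.

Step 14
Reactants: 20 bromochloro enone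
Product: 22 C4-bromo enone (4R,6R,9S,10S), via silyl dienol ether 21 (not isolated)
Conditions: TMSCl (3 equiv), LiHMDS (1.3 equiv), THF, −78 °C; then NBS (1.05 equiv), −78 → −20 °C
Reagents that add atoms: N-bromosuccinimide O=C1CCC(=O)N1Br; chlorotrimethylsilane C[Si](C)(C)Cl (silicon only in 21)
Why: Kinetic α′-deprotonation with in-situ silylation (much faster at −78 °C than E2 at the tertiary bromide) gives the cross-conjugated silyl dienol ether, which NBS brominates at C4 with bromine settling equatorial on the enone half-chair, but since the two faces of ring A differ only through the distant C10 chlorine the preference for the 4R epimer is expected to be modest and 22 is separated from its C4 epimer by chromatography.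

Step 15
Reactants: 22 C4-bromo enone
Product: 23 target (3S,4R,6R,9S,10S)
Conditions: DIBAL-H (1.2 equiv), CH2Cl2, −78 °C; aq. Rochelle salt
Reagents that add atoms: none
Why: In the 1,2-reduction with DIBAL-H the pseudo-axial C5 methyl group blocks the axial trajectory while C4–Br is equatorial, so hydride enters equatorially and the C3 hydroxyl ends pseudo-axial and cis to bromine (3S), a geometry from which the aluminium alkoxide cannot displace bromide, and the alkyl halides are inert at −78 °C.

**Compound list**
1 | dimedone (5,5-dimethylcyclohexane-1,3-dione) | CC1(C)CC(=O)CC(=O)C1 | starting material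
2 | isobutanol | CC(C)CO | starting material
3 | 3-isobutoxy-5,5-dimethylcyclohex-2-en-1-one | CC(C)COC1=CC(=O)CC(C)(C)C1 | intermediate
4 | 2-(2-bromoethyl)-2-methyl-1,3-dioxolane | CC1(CCBr)OCCO1 | starting material
5 | 2-(2-iodoethyl)-2-methyl-1,3-dioxolane | CC1(CCI)OCCO1 | intermediate
6 | rac-3-isobutoxy-5,5-dimethyl-6-[2-(2-methyl-1,3-dioxolan-2-yl)ethyl]cyclohex-2-en-1-one | O=C1C=C(OCC(C)C)CC(C)(C)C1CCC2(C)OCCO2 | intermediate
7 | [5-isobutoxy-3,3-dimethyl-2-[2-(2-methyl-1,3-dioxolan-2-yl)ethyl]cyclohexa-1,5-dien-1-yl]oxytrimethylsilane | CC(C)COC1=CC(O[Si](C)(C)C)=C(CCC2(C)OCCO2)C(C)(C)C1 | intermediate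
8 | methyl vinyl ketone (but-3-en-2-one) | C=CC(C)=O | starting material
9 | Michael adduct with the new arm as its trimethylsilyl enol ether (not isolated) | O=C1C=C(OCC(C)C)CC(C)(C)C1(CCC2(C)OCCO2)CC=C(C)O[Si](C)(C)C | intermediate
10 | rac-3-isobutoxy-5,5-dimethyl-6-[2-(2-methyl-1,3-dioxolan-2-yl)ethyl]-6-(3-oxobutyl)cyclohex-2-en-1-one | O=C1C=C(OCC(C)C)CC(C)(C)C1(CCC2(C)OCCO2)CCC(C)=O | intermediate
11 | 3-isobutoxy-5,5-dimethyl-6,6-bis(3-oxobutyl)cyclohex-2-en-1-one (achiral key-step precursor) | O=C1C=C(OCC(C)C)CC(C)(C)C1(CCC(C)=O)CCC(C)=O | intermediate
12 | (6S,9S,10R)-spiro ketol: ring A isobutyl vinylogous ester, C9(Me)OH, C10 acetyl cis to OH | O=C1C=C(OCC(C)C)CC(C)(C)[C@@]12CC[C@](C)(O)[C@H](C(C)=O)C2 | intermediate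
13 | (6S,9S,10R)-hydroxy acetate: C9(Me)OH, C10–OAc | O=C1C=C(OCC(C)C)CC(C)(C)[C@@]12CC[C@](C)(O)[C@H](OC(C)=O)C2 | intermediate
14 | C1 methyl carbinol triol, enol ether intact, C1 unassigned (not isolated) | CC1(O)C=C(OCC(C)C)CC(C)(C)[C@@]12CC[C@](C)(O)[C@H](O)C2 | intermediate
15 | (6S,9S,10R)-diol enone: C1–Me, C3=O, cis C9–OH/C10–OH | CC1=CC(=O)CC(C)(C)[C@@]12CC[C@](C)(O)[C@H](O)C2 | intermediate
16 | C9,C10 cyclic sulfite of 15 (mixture at sulfur) | CC1=CC(=O)CC(C)(C)[C@@]12CC[C@]3(C)OS(=O)O[C@@H]3C2 | intermediate
17 | C9,C10 cyclic sulfate of 15 | CC1=CC(=O)CC(C)(C)[C@@]12CC[C@]3(C)OS(=O)(=O)O[C@@H]3C2 | intermediate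
18 | lithium C9 sulfate monoester with C10–Cl (not isolated) | [Li+].CC1=CC(=O)CC(C)(C)[C@@]12CC[C@](C)(OS(=O)(=O)[O-])[C@@H](Cl)C2 | intermediate
19 | (6S,9S,10S)-chlorohydrin enone: C9–OH trans to C10–Cl | CC1=CC(=O)CC(C)(C)[C@@]12CC[C@](C)(O)[C@@H](Cl)C2 | intermediate
20 | (6S,9S,10S)-bromochloro enone: C9–Br trans to C10–Cl | CC1=CC(=O)CC(C)(C)[C@@]12CC[C@](C)(Br)[C@@H](Cl)C2 | intermediate
21 | C3 trimethylsilyl dienol ether of 20 (C3=C4, C1=C2; not isolated) | CC1=CC(O[Si](C)(C)C)=CC(C)(C)[C@@]12CC[C@](C)(Br)[C@@H](Cl)C2 | intermediate
22 | (4R,6R,9S,10S)-C4-bromo enone | CC1=CC(=O)[C@H](Br)C(C)(C)[C@@]12CC[C@](C)(Br)[C@@H](Cl)C2 | intermediate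
23 | target, (3S,4R,6R,9S,10S) | CC1=C[C@H](O)[C@H](Br)C(C)(C)[C@@]12CC[C@](C)(Br)[C@@H](Cl)C2 | target

**Step count**
Total steps: 15. Longest linear sequence: 14 (steps 1 and 3–15, from dimedone).

**Steps most likely to fail**

Step 7. Several things may go wrong:
- The two enantiotopic arms may be discriminated insufficiently.
- C–C bond formation onto an unactivated ketone may be slow.
- Prolonged contact with the catalyst may dehydrate the ketol or racemise it through retro-aldol cleavage.

The fallback sets out from 11 and comes back at 12. The same C9–C10 bond is closed under the same chair control with an achiral primary amine salt (n-butylammonium acetate, toluene, rt). This gives the racemic ketol F1. The enantiomers are then separated by preparative chromatography on a chiral stationary phase, so asymmetric catalysis is replaced by a resolution.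

Step 13. Once C1 carries its methyl group, ring B is expected to prefer the chair with C5 axial. In that chair C10–Cl is equatorial and cannot shield or bridge. The C9 cation may therefore be captured on the face syn to chlorine, or it may lose a proton.

The fallback sets out from 13 and comes back at 20. Both substitutions are moved ahead of the C1 methylation, where ring B still holds the chair of step 7:
1. 13 is methanolysed (K2CO3, MeOH) to the diol vinylogous ester F2.
2. F2 is converted with SOCl2/Et3N into the cyclic sulfite F3.
3. F3 is oxidised with catalytic RuCl3/NaIO4, with short contact time, to the cyclic sulfate F4.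
4. F4 is opened with LiCl and hydrolysed to the chlorohydrin vinylogous ester F5.
5. In F5, C9–OH and C10–Cl are trans-diaxial, so TMSBr ionises C9 with chlorine antiperiplanar. Bromide enters axially, anti to chlorine, to give the bromochloro vinylogous ester F6.
6. F6 is then treated with the weakly basic MeLi/CeCl3 reagent at −78 °C and aqueous HCl, which gives 20.

Step 14. Facial selectivity in the attack of NBS on the planar dienol ether may be poor, because only the remote C10 chlorine distinguishes the two faces of ring A.

The fallback sets out from 20 and comes back at 22. The bromination is run without any claim to selectivity, and the problem is moved to a separation-and-recycling loop: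
1. The mixture of 22 and its C4 epimer F7 is reduced with DIBAL-H. Each epimer gives its own cis-bromohydrin under the local control of the C5 methyl group.
2. Target 23 is separated from the (3R,4S)-bromohydrin F8.
3. F8 is re-oxidised with Dess–Martin periodinane to F7.
4. F7 is equilibrated through its enol with triethylamine in CH2Cl2 to the 22/F7 mixture, which re-enters the route at 22.

**Further compounds**
F1 | step 7 | racemic ketol (12 and its mirror image) | O=C1C=C(OCC(C)C)CC(C)(C)[C@@]12CC[C@](C)(O)[C@H](C(C)=O)C2.O=C1C=C(OCC(C)C)CC(C)(C)[C@]12CC[C@@](C)(O)[C@@H](C(C)=O)C2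
F2 | step 13 | diol vinylogous ester | O=C1C=C(OCC(C)C)CC(C)(C)[C@@]12CC[C@](C)(O)[C@H](O)C2
F3 | step 13 | cyclic sulfite of F2 (mixture at sulfur) | O=C1C=C(OCC(C)C)CC(C)(C)[C@@]12CC[C@]3(C)OS(=O)O[C@@H]3C2
F4 | step 13 | cyclic sulfate of F2 | O=C1C=C(OCC(C)C)CC(C)(C)[C@@]12CC[C@]3(C)OS(=O)(=O)O[C@@H]3C2
F5 | step 13 | chlorohydrin vinylogous ester | O=C1C=C(OCC(C)C)CC(C)(C)[C@@]12CC[C@](C)(O)[C@@H](Cl)C2
F6 | step 13 | bromochloro vinylogous ester | O=C1C=C(OCC(C)C)CC(C)(C)[C@@]12CC[C@](C)(Br)[C@@H](Cl)C2
F7 | step 14 | C4 epimer of 22 | CC1=CC(=O)[C@@H](Br)C(C)(C)[C@@]12CC[C@](C)(Br)[C@@H](Cl)C2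
F8 | step 14 | (3R,4S)-bromohydrin, diastereomer of 23 | CC1=C[C@@H](O)[C@@H](Br)C(C)(C)[C@@]12CC[C@](C)(Br)[C@@H](Cl)C2
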